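**Retrosynthetic overview**

1. The (2S)-flavanone is opened at the O7 protecting group and then at C2–C1' by a Rh-catalysed enantioselective 1,4-addition of a ring B arylboronic acid to a 7-O-MOM-8-prenylchromone. Rings A and C are bought together as 7-hydroxychromone, and the C8 prenyl group comes from iodination and Stille coupling.
2. The ring B boronic acid comes from the aryl chloride 6-chloro-2,2-dimethyl-8-prenylchroman.
3. Key disconnection: both bonds that fuse the dihydropyran ring to ring B, ArC–CH2 (C4–C4a of the chroman) and ArC–O (O1–C8a), are cut together. This gives 4-chloro-1-iodo-2-prenylbenzene and 4-bromo-2-methylbutan-2-ol, joined in one Pd/norbornene (Catellani-type) ortho C–H alkylation/ipso etherification.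
4. Enabling feature: O1 and the benzylic CH2 (C4) of the dihydropyran ring sit on two adjacent carbons of ring B (C4' and C5'). C4' has the prenyl-bearing C3' on its other side, and the oxygen-bearing C2 of the dihydropyran ring is quaternary (gem-dimethyl). An iodide at C4' with a single free ortho C–H is therefore a Catellani substrate, and the tertiary alkoxide that ends the sequence cannot undergo β-hydride elimination.
5. Ring order: rings A and C preformed; dihydropyran ring on ring B in step 2; fragment union at C2 of ring C in step 7 sets the only stereocentre.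

Key step: step 2

Assumption: C2 of the target is (S); the (S)-antipode of the bisphosphine in step 7 is assumed to give this sense, as it does with 2-cyclohexenone, and the (R)-ligand would be used if a model run shows the opposite.

**Route**

Step 1
Reactants: 1 2-(bromomethyl)-4-chloro-1-iodobenzene; 2 (2-methylprop-1-en-1-yl)magnesium bromide
Product: 3 4-chloro-1-iodo-2-(3-methylbut-2-en-1-yl)benzene
Conditions: 2 (1.2 equiv), CuI (5 mol %), THF, −30 to 0 °C
Reagents that add atoms: none
Why: Copper-catalysed cross-coupling of a benzylic bromide with an alkenyl Grignard reagent is fast at low temperature, where the aryl C–I and C–Cl bonds should not undergo halogen–magnesium exchange, and the alkene position of the prenyl group is fixed by the reagent.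

Step 2
Reactants: 3 4-chloro-1-iodo-2-(3-methylbut-2-en-1-yl)benzene; 4 4-bromo-2-methylbutan-2-ol
Product: 5 6-chloro-2,2-dimethyl-8-(3-methylbut-2-en-1-yl)-3,4-dihydro-2H-chromene
Conditions: 4 (2 equiv), Pd(OAc)2 (5 mol %), XPhos (10 mol %), norbornene (50 mol %), Cs2CO3 (2.5 equiv), 1,4-dioxane, 90 °C
Reagents that add atoms: none
Why: Proposed new method: oxidative addition of zerovalent palladium into the C–I bond of 3, norbornene insertion and C–H palladation at the only free ortho position should give the aryl–norbornyl palladacycle, which is alkylated by the primary bromide 4 through a tetravalent palladium intermediate (new ArC–CH2 bond); the now doubly ortho-substituted arene then expels norbornene by β-carbon elimination. The divalent arylpalladium species that results is captured by its own pendant tertiary alkoxide, and C–O reductive elimination from the seven-membered aryl(alkoxo)palladium chelate closes the six-membered dihydropyran ring (new ArC–O bond), the C–C bond of that ring having been made intermolecularly just before. The closest known reaction types are the Pd/norbornene ortho-alkylation/ipso-amination of aryl iodides with bromoalkylamines to tetrahydroquinolines, the Pd/norbornene annulation of aryl iodides with epoxides to 2,3-dihydrobenzofurans, and the Pd-catalysed intramolecular etherification of aryl halides with tertiary alcohols to 2,2-dimethylchromans; what is new is the six-membered ipso-etherification with a bromo alcohol. No stereocentre is formed. Selectivity is secured by the substrate: the prenyl group blocks one ortho position so that only the C–H on the other side of iodine is alkylated and norbornene is released, the tertiary alkoxide has no hydrogen on the carbinol carbon and cannot β-hydride eliminate, the gem-dimethyl group favours chelation and ring closure, the C–Cl bond adds to palladium far more slowly than C–I, and the trisubstituted prenyl alkene is a much poorer carbopalladation partner than strained norbornene.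

Step 3
Reactants: 5 6-chloro-2,2-dimethyl-8-(3-methylbut-2-en-1-yl)-3,4-dihydro-2H-chromene
Product: 6 [2,2-dimethyl-8-(3-methylbut-2-en-1-yl)-3,4-dihydro-2H-chromen-6-yl]boronic acid
Conditions: B2(OH)4 (2 equiv), Pd(OAc)2 (2 mol %), XPhos (4 mol %), KOAc (3 equiv), EtOH, 80 °C
Reagents that add atoms: tetrahydroxydiboron, OB(O)B(O)O
Why: Miyaura borylation of an aryl chloride with tetrahydroxydiboron under a Pd/XPhos catalyst should give the boronic acid directly, the aryl ether and the trisubstituted alkene being inert.

Step 4
Reactants: 7 7-hydroxy-4H-chromen-4-one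
Product: 8 7-hydroxy-8-iodo-4H-chromen-4-one
Conditions: N-iodosuccinimide (1.05 equiv), DMF, 0 °C to rt
Reagents that add atoms: N-iodosuccinimide, O=C1CCC(=O)N1I
Why: Electrophilic aromatic iodination of the phenol should go to C8, the most nucleophilic position of a 7-hydroxychromone (ortho to OH and to the ring oxygen, across the C7–C8 bond of higher double-bond character), as in the C8-selective halogenation of 7-hydroxycoumarins and isoflavones.

Step 5
Reactants: 8 7-hydroxy-8-iodo-4H-chromen-4-one
Product: 9 8-iodo-7-(methoxymethoxy)-4H-chromen-4-one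
Conditions: MOMCl (1.3 equiv), K2CO3 (2 equiv), acetone, 0 °C to rt
Reagents that add atoms: chloromethyl methyl ether, COCCl
Why: Williamson-type O-alkylation of the acidic 7-OH (a vinylogous carboxylic acid) gives a MOM ether that is stable to the Pd and Rh steps that follow.

Step 6
Reactants: 9 8-iodo-7-(methoxymethoxy)-4H-chromen-4-one; 10 tributyl(3-methylbut-2-en-1-yl)stannane
Product: 11 7-(methoxymethoxy)-8-(3-methylbut-2-en-1-yl)-4H-chromen-4-one
Conditions: 10 (1.3 equiv), Pd(PPh3)4 (5 mol %), DMF, 90 °C
Reagents that add atoms: none
Why: Stille cross-coupling of an aryl iodide with a prenylstannane, in which the allylpalladium intermediate should reductively eliminate at its less hindered terminus and so give the linear 3-methylbut-2-enyl group.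

Step 7
Reactants: 11 7-(methoxymethoxy)-8-(3-methylbut-2-en-1-yl)-4H-chromen-4-one; 6 [2,2-dimethyl-8-(3-methylbut-2-en-1-yl)-3,4-dihydro-2H-chromen-6-yl]boronic acid
Product: 12 (2S)-2-[2,2-dimethyl-8-(3-methylbut-2-en-1-yl)-3,4-dihydro-2H-chromen-6-yl]-7-(methoxymethoxy)-8-(3-methylbut-2-en-1-yl)-2,3-dihydro-4H-chromen-4-one
Conditions: 6 (1.5 equiv), [RhCl(C2H4)2]2 (2.5 mol %), (S)-6,6'-dimethoxy-2,2'-bis[bis(3,4,5-trifluorophenyl)phosphino]biphenyl (5.5 mol %), KOH (20 mol %), toluene/H2O 10:1, 30 °C
Reagents that add atoms: none
Why: Rhodium-catalysed enantioselective 1,4-addition of an arylboronic acid to a chromone (Hayashi–Miyaura reaction), a known entry to flavanones, in which the aryl–rhodium species adds across C2=C3 on the enone face left open by the C2-symmetric bisphosphine and so sets C2 as (S), while the mild, nearly neutral medium should prevent retro-oxa-Michael ring opening.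

Step 8
Reactants: 12 (2S)-2-[2,2-dimethyl-8-(3-methylbut-2-en-1-yl)-3,4-dihydro-2H-chromen-6-yl]-7-(methoxymethoxy)-8-(3-methylbut-2-en-1-yl)-2,3-dihydro-4H-chromen-4-one
Product: 13 (2S)-2-[2,2-dimethyl-8-(3-methylbut-2-en-1-yl)-3,4-dihydro-2H-chromen-6-yl]-7-hydroxy-8-(3-methylbut-2-en-1-yl)-2,3-dihydro-4H-chromen-4-one (CNP0272905.1)
Conditions: HCl (conc., catalytic), MeOH, rt to 40 °C, short reaction time
Reagents that add atoms: none
Why: Acid-catalysed acetal exchange with methanol removes the MOM ether; C2 is not epimerised under acid, and low temperature and short time should spare the two prenyl groups.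

**Compound list**

1 | 2-(bromomethyl)-4-chloro-1-iodobenzene | BrCc1cc(Cl)ccc1I | starting material
2 | (2-methylprop-1-en-1-yl)magnesium bromide | CC(C)=C[Mg]Br | starting material
3 | 4-chloro-1-iodo-2-(3-methylbut-2-en-1-yl)benzene | CC(C)=CCc1cc(Cl)ccc1I | intermediate
4 | 4-bromo-2-methylbutan-2-ol | CC(C)(O)CCBr | starting material
5 | 6-chloro-2,2-dimethyl-8-(3-methylbut-2-en-1-yl)-3,4-dihydro-2H-chromene | CC(C)=CCc1cc(Cl)cc2c1OC(C)(C)CC2 | intermediate
6 | [2,2-dimethyl-8-(3-methylbut-2-en-1-yl)-3,4-dihydro-2H-chromen-6-yl]boronic acid | CC(C)=CCc1cc(B(O)O)cc2c1OC(C)(C)CC2 | intermediate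
7 | 7-hydroxy-4H-chromen-4-one | O=c1ccoc2cc(O)ccc12 | starting material
8 | 7-hydroxy-8-iodo-4H-chromen-4-one | O=c1ccoc2c(I)c(O)ccc12 | intermediate
9 | 8-iodo-7-(methoxymethoxy)-4H-chromen-4-one | COCOc1ccc2c(=O)ccoc2c1I | intermediate
10 | tributyl(3-methylbut-2-en-1-yl)stannane | CCCC[Sn](CCCC)(CCCC)CC=C(C)C | starting material
11 | 7-(methoxymethoxy)-8-(3-methylbut-2-en-1-yl)-4H-chromen-4-one | COCOc1ccc2c(=O)ccoc2c1CC=C(C)C | intermediate
12 | (2S)-2-[2,2-dimethyl-8-(3-methylbut-2-en-1-yl)-3,4-dihydro-2H-chromen-6-yl]-7-(methoxymethoxy)-8-(3-methylbut-2-en-1-yl)-2,3-dihydro-4H-chromen-4-one | CC(C)=CCc1cc([C@@H]2CC(=O)c3ccc(OCOC)c(CC=C(C)C)c3O2)cc2c1OC(C)(C)CC2 | intermediate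
13 | (2S)-2-[2,2-dimethyl-8-(3-methylbut-2-en-1-yl)-3,4-dihydro-2H-chromen-6-yl]-7-hydroxy-8-(3-methylbut-2-en-1-yl)-2,3-dihydro-4H-chromen-4-one | CC(C)=CCc1cc([C@@H]2CC(=O)c3ccc(O)c(CC=C(C)C)c3O2)cc2c1OC(C)(C)CC2 | target

**Step count**

Total steps: 8. Longest linear sequence: 5 steps (steps 1, 2, 3, 7, 8; the chromone arm, steps 4, 5, 6, 7, 8, is equally long).

**Steps most likely to fail**

Step 2 (Proposed new method). The ipso C–O reductive elimination may lose to premature termination of the arylpalladium intermediate (reduction at the ipso carbon), to slow reaction at the C–Cl bond once the iodide is used up, or to base-induced loss of 4 by elimination or oxetane formation.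
Fallback with known chemistry, setting out from 3 and returning at 5:
- Copper-catalysed hydroxylation of the aryl iodide (CuI, 1,10-phenanthroline, KOH, DMSO/H2O, 100 °C) should give 4-chloro-2-(3-methylbut-2-en-1-yl)phenol F1.
- Ortho-selective chromenylation of F1 with 3-methylbut-2-enal (PhB(OH)2, AcOH, toluene, reflux, water removal; ortho-quinone methide formation and 6π oxa-electrocyclisation) should give 6-chloro-2,2-dimethyl-8-(3-methylbut-2-en-1-yl)-2H-chromene F2.
- Diimide reduction (2-nitrobenzenesulfonyl hydrazide, Et3N, CH2Cl2, rt) should saturate the cis-disubstituted chromene double bond in preference to the trisubstituted prenyl alkene and give 5.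

Step 7. Carbometalation of the electron-rich 7-alkoxychromone may be slow, so that protodeboronation of 6 competes, and base-induced ring opening and reclosure of the product may erode the enantiomeric purity.
Fallback, setting out from 11 and 6 and returning at 12:
- The addition is run without asymmetric induction ([Rh(OH)(cod)]2, cod = 1,5-cyclooctadiene, dioxane/H2O, 50 °C) to give the racemic flavanone F3.
- The enantiomers are separated by preparative HPLC on a chiral stationary phase to give 12.
- The (2R)-enantiomer F4 is racemised through reversible ring opening (catalytic DBU, MeOH, rt) and separated again.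

Step 6. Oxidative addition and transmetalation at the iodide flanked by two oxygen substituents may be slow, and allylic transposition may give the 1,1-dimethylallyl isomer in place of the prenyl group.
Fallback, setting out from 7 and returning at 11 (it also bypasses steps 4 and 5):
- O-alkylation of 7 with 3-chloro-3-methylbut-1-yne (CuCl2 catalytic, DBU, MeCN, 0 °C) should give 7-[(2-methylbut-3-yn-2-yl)oxy]-4H-chromen-4-one F5.
- Semihydrogenation (H2, Pd/CaCO3 poisoned with Pb(OAc)2, quinoline, EtOAc) should give 7-[(2-methylbut-3-en-2-yl)oxy]-4H-chromen-4-one F6.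
- Aromatic Claisen rearrangement (N,N-diethylaniline, 190 °C) should move the allyl unit to C8 with inversion of its termini and give 7-hydroxy-8-(3-methylbut-2-en-1-yl)-4H-chromen-4-one F7.
- F7 is protected as in step 5 (MOMCl, K2CO3, acetone) to give 11.

**Further compounds**

F1 | step 2 | 4-chloro-2-(3-methylbut-2-en-1-yl)phenol | CC(C)=CCc1cc(Cl)ccc1O
F2 | step 2 | 6-chloro-2,2-dimethyl-8-(3-methylbut-2-en-1-yl)-2H-chromene | CC(C)=CCc1cc(Cl)cc2c1OC(C)(C)C=C2
F3 | step 7 | racemic 2-[2,2-dimethyl-8-(3-methylbut-2-en-1-yl)-3,4-dihydro-2H-chromen-6-yl]-7-(methoxymethoxy)-8-(3-methylbut-2-en-1-yl)-2,3-dihydro-4H-chromen-4-one | CC(C)=CCc1cc(C2CC(=O)c3ccc(OCOC)c(CC=C(C)C)c3O2)cc2c1OC(C)(C)CC2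
F4 | step 7 | (2R)-2-[2,2-dimethyl-8-(3-methylbut-2-en-1-yl)-3,4-dihydro-2H-chromen-6-yl]-7-(methoxymethoxy)-8-(3-methylbut-2-en-1-yl)-2,3-dihydro-4H-chromen-4-one | CC(C)=CCc1cc([C@H]2CC(=O)c3ccc(OCOC)c(CC=C(C)C)c3O2)cc2c1OC(C)(C)CC2
F5 | step 6 | 7-[(2-methylbut-3-yn-2-yl)oxy]-4H-chromen-4-one | C#CC(C)(C)Oc1ccc2c(=O)ccoc2c1
F6 | step 6 | 7-[(2-methylbut-3-en-2-yl)oxy]-4H-chromen-4-one | C=CC(C)(C)Oc1ccc2c(=O)ccoc2c1
F7 | step 6 | 7-hydroxy-8-(3-methylbut-2-en-1-yl)-4H-chromen-4-one | CC(C)=CCc1c(O)ccc2c(=O)ccoc12
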